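**Plan**

1. Ring A is a butyrylphloroglucinol joined by two CH2 bridges to rings B and C. Each of B and C holds a ring carbon with two methyl groups, so both are 6,6-dimethylcyclohexa-2,4-dienones that cannot aromatise. That is the product expected when a 4,4-dimethylcyclobutenone is annulated with an alkyne.
2. Retrosynthetic cuts: first the three O–benzyl bonds and the two ring–propionyl C–C bonds. Then, in each of rings B and C, the two ring bonds flanking the CH–C(O) pair, giving one molecule of ethoxyacetylene per ring and a cyclobutenone. Last, the two CH2–C(ring B/C) bridge bonds, giving a ring A dialdehyde and 2,2-dimethylcyclobutane-1,3-dione.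
3. Forward: ring A is finished first (diformylation, butyrylation, benzylation). The four-membered ring is made from dimethylketene and ethoxyacetylene and attached twice through the bridges. Rings B and C then form together in one two-directional annulation that takes up two molecules of ethoxyacetylene, and hydrolysis, C-propionylation and hydrogenolysis complete the target.
4. Stereochemistry: the target is achiral, with no stereocentre and no configured double bond. Nothing has to be set, and the only selectivity at stake is the regiochemistry of the annulation.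

Key step: step 8

Assumption: every enolised β-dicarbonyl unit is drawn as one tautomer (for 21 the one in the target SMILES) although each is a fast tautomeric mixture; the transient compound 15 is a mixture of diastereomers, and 19 is drawn as one of the possible enol esters.

**Route**

Step 1
Reactants: 1 phloroglucinol
Product: 2 2,4,6-trihydroxybenzene-1,3-dicarbaldehyde
Conditions: POCl3 (2.5 equiv), DMF, 1,4-dioxane, 0 °C to rt; then H2O, rt
Reagents that add atoms: N,N-dimethylformamide, CN(C)C=O; water, O
Why: Vilsmeier–Haack formylation, in which the chloroiminium ion attacks the very electron-rich ring twice and the two iminium groups then deactivate the last free position, so the reaction should stop at the dialdehyde.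

Step 2
Reactants: 2 2,4,6-trihydroxybenzene-1,3-dicarbaldehyde; 3 butyryl chloride
Product: 4 5-butanoyl-2,4,6-trihydroxybenzene-1,3-dicarbaldehyde
Conditions: AlCl3 (4 equiv), PhNO2, 60 °C; then ice, 1 M HCl
Reagents that add atoms: none
Why: Friedel–Crafts acylation at the one remaining ring carbon, which three hydroxyl groups still activate (exhaustive C-acylation of phloroglucinol is standard), with any aryl ester formed first passing on by Fries rearrangement.

Step 3
Reactants: 4 5-butanoyl-2,4,6-trihydroxybenzene-1,3-dicarbaldehyde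
Product: 5 2,4,6-tris(benzyloxy)-5-butanoylbenzene-1,3-dicarbaldehyde
Conditions: BnBr (4 equiv), K2CO3 (4 equiv), DMF, 60 °C
Reagents that add atoms: benzyl bromide, BrCc1ccccc1
Why: Williamson etherification of three acidic, carbonyl-flanked phenols in a dipolar aprotic solvent, where O-alkylation should dominate and every ring carbon is already substituted.

Step 4
Reactants: 6 isobutyryl chloride; 7 ethoxyacetylene
Product: 9 3-ethoxy-4,4-dimethylcyclobut-2-en-1-one, via dimethylketene 8 (not isolated)
Conditions: Et3N (1.1 equiv), ethoxyacetylene (2 equiv), Et2O, slow addition of 6, rt to 35 °C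
Reagents that add atoms: none
Why: Dehydrochlorination gives dimethylketene, which is trapped by the electron-rich alkyne in a regioselective thermal [2+2] cycloaddition (ketene carbonyl carbon to the C–H carbon of the ynol ether), the standard entry to 3-alkoxycyclobutenones.

Step 5
Reactants: 9 3-ethoxy-4,4-dimethylcyclobut-2-en-1-one
Product: 10 3-hydroxy-4,4-dimethylcyclobut-2-en-1-one (enol form of 2,2-dimethylcyclobutane-1,3-dione)
Conditions: 1 M aq. HCl, THF, 0 °C to rt
Reagents that add atoms: water, O
Why: Acid hydrolysis of a vinylogous ester, giving a strong vinylogous acid that is stable as its enol.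

Step 6
Reactants: 5 2,4,6-tris(benzyloxy)-5-butanoylbenzene-1,3-dicarbaldehyde; 10 3-hydroxy-4,4-dimethylcyclobut-2-en-1-one
Product: 12 1-[2,4,6-tris(benzyloxy)-3,5-bis[(2-hydroxy-3,3-dimethyl-4-oxocyclobut-1-en-1-yl)methyl]phenyl]butan-1-one, via bis-alkylidene dione 11 (not isolated)
Conditions: 10 (2.4 equiv), Hantzsch ester (diethyl 2,6-dimethyl-1,4-dihydropyridine-3,5-dicarboxylate, 2.4 equiv), L-proline (20 mol%), CH2Cl2, rt
Reagents that add atoms: none
Why: Three-component reductive alkylation (amine-catalysed Knoevenagel condensation, then transfer hydrogenation of the alkylidene dione by the Hantzsch ester), a reaction established for acidic cyclic 1,3-diones with aromatic aldehydes and one that leaves the aryl ketone and benzyl ethers untouched.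

Step 7
Reactants: 12 1-[2,4,6-tris(benzyloxy)-3,5-bis[(2-hydroxy-3,3-dimethyl-4-oxocyclobut-1-en-1-yl)methyl]phenyl]butan-1-one
Product: 13 1-[2,4,6-tris(benzyloxy)-3,5-bis[(2-ethoxy-3,3-dimethyl-4-oxocyclobut-1-en-1-yl)methyl]phenyl]butan-1-one
Conditions: EtOH (3 equiv), PPh3 (2.6 equiv), DIAD (2.6 equiv), THF, 0 °C to rt
Reagents that add atoms: ethanol, CCO
Why: Mitsunobu O-alkylation of a vinylogous carboxylic acid, which should alkylate on oxygen, and because the two carbonyl oxygens of each dione unit are equivalent only one enol ether can form.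

Step 8
Reactants: 13 1-[2,4,6-tris(benzyloxy)-3,5-bis[(2-ethoxy-3,3-dimethyl-4-oxocyclobut-1-en-1-yl)methyl]phenyl]butan-1-one; 7 ethoxyacetylene
Product: 17 1-[2,4,6-tris(benzyloxy)-3,5-bis[(2,6-diethoxy-3,3-dimethyl-4-oxocyclohexa-1,5-dien-1-yl)methyl]phenyl]butan-1-one, via bis(vinylketene) 14 (not isolated), via bis(vinylcyclobutenone) 15 (not isolated), via bis(dienylketene) 16 (not isolated)
Conditions: 7 (10 equiv), degassed toluene (0.05 M), sealed tube, 90 °C
Reagents that add atoms: ethoxyacetylene (the second molecule of 7 taken up), CCOC#C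
Why: Proposed new method: each 3-ethoxy-4,4-dimethylcyclobutenone should open thermally (4π, conrotatory) to a vinylketene whose central carbon is attacked by the unsubstituted, nucleophilic carbon of one molecule of ethoxyacetylene, the [2+2] adduct 15 then reopens (4π) to dienylketene 16, and this closes by a thermal disrotatory 6π-electrocyclisation between the ketene carbon and the dimethyl-bearing terminus; the closest known reaction type is the Danheiser benzannulation of cyclobutenones with alkoxyalkynes, here held at the dienone stage. Rings B and C are each closed in the same way, as six-membered carbocycles by 6π-electrocyclisation of the dienylketene whose ketene arm lies cis to the 1-ethoxy-2-methylpropenyl arm, the bond formed being C(=O)–C(CH3)2. No stereocentre is created in 17, since the quaternary carbons of 15 are transient and become trigonal again in the second ring opening, and the equation is a pure addition in which 13 and two molecules of 7 (one per cyclobutenone) give 17 with nothing split off. The step needs regioselectivity in the ketene–alkyne [2+2], which the polarised ynol ether secures by joining its C–H carbon to the ketene carbonyl carbon and its ethoxy-bearing carbon to the bridge-bearing carbon, so that the ring C–H ends up where the propionyl group belongs. It also needs the cascade to stop before aromatisation and the ketenes to survive, which is secured by the two methyl groups on the sp3 terminus (no hydrogen to lose, no E/Z question in the first opening) and by the absence of any O–H or N–H group in 13. Opening of 15 in the unproductive sense should revert through the cyclobutenone until the productive dienylketene geometry is drained by ring closure.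

Step 9
Reactants: 17 1-[2,4,6-tris(benzyloxy)-3,5-bis[(2,6-diethoxy-3,3-dimethyl-4-oxocyclohexa-1,5-dien-1-yl)methyl]phenyl]butan-1-one
Product: 18 1-[2,4,6-tris(benzyloxy)-3,5-bis[(2,4-dihydroxy-3,3-dimethyl-6-oxocyclohexa-1,4-dien-1-yl)methyl]phenyl]butan-1-one
Conditions: 2 M aq. HCl, THF, 50 °C
Reagents that add atoms: water, O
Why: Acid hydrolysis of the vinylogous ester and of the dienol ether in each ring to the enolised β-triketone, under conditions that aryl benzyl ethers tolerate.

Step 10
Reactants: 18 1-[2,4,6-tris(benzyloxy)-3,5-bis[(2,4-dihydroxy-3,3-dimethyl-6-oxocyclohexa-1,4-dien-1-yl)methyl]phenyl]butan-1-one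
Product: 20 1-[2,4,6-tris(benzyloxy)-3,5-bis[(2,4-dihydroxy-3,3-dimethyl-6-oxo-5-propanoylcyclohexa-1,4-dien-1-yl)methyl]phenyl]butan-1-one, via bis(enol propanoate) 19 (not isolated)
Conditions: propionic acid (2.4 equiv), DCC (2.6 equiv), DMAP (3 equiv), CH2Cl2, rt
Reagents that add atoms: propionic acid, CCC(=O)O
Why: Steglich-type O-acylation of the enol followed by DMAP-mediated O-to-C acyl migration, the standard way to 2-acylcyclohexane-1,3-diones and acylated cyclic β-triketones, with the unsubstituted ring carbon between two carbonyls as the only site that can hold the acyl group as a chelated enol.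

Step 11
Reactants: 20 1-[2,4,6-tris(benzyloxy)-3,5-bis[(2,4-dihydroxy-3,3-dimethyl-6-oxo-5-propanoylcyclohexa-1,4-dien-1-yl)methyl]phenyl]butan-1-one
Product: 21 1-[2,4,6-trihydroxy-3,5-bis[(2,4-dihydroxy-3,3-dimethyl-6-oxo-5-propanoylcyclohexa-1,4-dien-1-yl)methyl]phenyl]butan-1-one (CNP0212485.0)
Conditions: H2 (1 atm), Pd/C (10 wt%), EtOAc, rt
Reagents that add atoms: none
Why: Hydrogenolysis of aryl benzyl ethers over palladium on carbon, which should leave the chelated enolised triketones and the aryl ketone unreduced at ambient pressure and temperature.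

**Compound list**

1 | phloroglucinol | Oc1cc(O)cc(O)c1 | starting material
2 | 2,4,6-trihydroxybenzene-1,3-dicarbaldehyde | O=Cc1c(O)cc(O)c(C=O)c1O | intermediate
3 | butyryl chloride | CCCC(Cl)=O | starting material
4 | 5-butanoyl-2,4,6-trihydroxybenzene-1,3-dicarbaldehyde | CCCC(=O)c1c(O)c(C=O)c(O)c(C=O)c1O | intermediate
5 | 2,4,6-tris(benzyloxy)-5-butanoylbenzene-1,3-dicarbaldehyde | CCCC(=O)c1c(OCc2ccccc2)c(C=O)c(OCc2ccccc2)c(C=O)c1OCc1ccccc1 | intermediate
6 | isobutyryl chloride | CC(C)C(Cl)=O | starting material
7 | ethoxyacetylene | CCOC#C | starting material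
8 | dimethylketene | CC(C)=C=O | intermediate (not isolated)
9 | 3-ethoxy-4,4-dimethylcyclobut-2-en-1-one | CCOC1=CC(=O)C1(C)C | intermediate
10 | 3-hydroxy-4,4-dimethylcyclobut-2-en-1-one | CC1(C)C(O)=CC1=O | intermediate
11 | bis-alkylidene dione, 1-[2,4,6-tris(benzyloxy)-3,5-bis[(3,3-dimethyl-2,4-dioxocyclobutylidene)methyl]phenyl]butan-1-one | CCCC(=O)c1c(OCc2ccccc2)c(C=C2C(=O)C(C)(C)C2=O)c(OCc2ccccc2)c(C=C2C(=O)C(C)(C)C2=O)c1OCc1ccccc1 | intermediate (not isolated)
12 | 1-[2,4,6-tris(benzyloxy)-3,5-bis[(2-hydroxy-3,3-dimethyl-4-oxocyclobut-1-en-1-yl)methyl]phenyl]butan-1-one | CCCC(=O)c1c(OCc2ccccc2)c(CC2=C(O)C(C)(C)C2=O)c(OCc2ccccc2)c(CC2=C(O)C(C)(C)C2=O)c1OCc1ccccc1 | intermediate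
13 | 1-[2,4,6-tris(benzyloxy)-3,5-bis[(2-ethoxy-3,3-dimethyl-4-oxocyclobut-1-en-1-yl)methyl]phenyl]butan-1-one | CCCC(=O)c1c(OCc2ccccc2)c(CC2=C(OCC)C(C)(C)C2=O)c(OCc2ccccc2)c(CC2=C(OCC)C(C)(C)C2=O)c1OCc1ccccc1 | intermediate (key-step precursor)
14 | bis(vinylketene), both arms ArCH2–C(=C=O)–C(OEt)=C(CH3)2 | CCCC(=O)c1c(OCc2ccccc2)c(CC(=C=O)C(OCC)=C(C)C)c(OCc2ccccc2)c(CC(=C=O)C(OCC)=C(C)C)c1OCc1ccccc1 | intermediate (not isolated)
15 | bis(vinylcyclobutenone), both arms 3-ethoxy-4-(1-ethoxy-2-methylprop-1-enyl)-4-(arylmethyl)cyclobut-2-en-1-one, diastereomer mixture | CCCC(=O)c1c(OCc2ccccc2)c(CC2(C(OCC)=C(C)C)C(=O)C=C2OCC)c(OCc2ccccc2)c(CC2(C(OCC)=C(C)C)C(=O)C=C2OCC)c1OCc1ccccc1 | intermediate (not isolated)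
16 | bis(dienylketene), both arms with the ketene-bearing CH cis to the 1-ethoxy-2-methylpropenyl group | CCCC(=O)c1c(OCc2ccccc2)c(C/C(C(OCC)=C(C)C)=C(OCC)/C=C=O)c(OCc2ccccc2)c(C/C(C(OCC)=C(C)C)=C(OCC)/C=C=O)c1OCc1ccccc1 | intermediate (not isolated)
17 | 1-[2,4,6-tris(benzyloxy)-3,5-bis[(2,6-diethoxy-3,3-dimethyl-4-oxocyclohexa-1,5-dien-1-yl)methyl]phenyl]butan-1-one | CCCC(=O)c1c(OCc2ccccc2)c(CC2=C(OCC)C(C)(C)C(=O)C=C2OCC)c(OCc2ccccc2)c(CC2=C(OCC)C(C)(C)C(=O)C=C2OCC)c1OCc1ccccc1 | intermediate (key-step product)
18 | 1-[2,4,6-tris(benzyloxy)-3,5-bis[(2,4-dihydroxy-3,3-dimethyl-6-oxocyclohexa-1,4-dien-1-yl)methyl]phenyl]butan-1-one | CCCC(=O)c1c(OCc2ccccc2)c(CC2=C(O)C(C)(C)C(O)=CC2=O)c(OCc2ccccc2)c(CC2=C(O)C(C)(C)C(O)=CC2=O)c1OCc1ccccc1 | intermediate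
19 | bis(enol propanoate) of 18, ester on the enol oxygen next to the ring C–H | CCCC(=O)c1c(OCc2ccccc2)c(CC2=C(O)C(C)(C)C(OC(=O)CC)=CC2=O)c(OCc2ccccc2)c(CC2=C(O)C(C)(C)C(OC(=O)CC)=CC2=O)c1OCc1ccccc1 | intermediate (not isolated)
20 | 1-[2,4,6-tris(benzyloxy)-3,5-bis[(2,4-dihydroxy-3,3-dimethyl-6-oxo-5-propanoylcyclohexa-1,4-dien-1-yl)methyl]phenyl]butan-1-one | CCCC(=O)c1c(OCc2ccccc2)c(CC2=C(O)C(C)(C)C(O)=C(C(=O)CC)C2=O)c(OCc2ccccc2)c(CC2=C(O)C(C)(C)C(O)=C(C(=O)CC)C2=O)c1OCc1ccccc1 | intermediate
21 | CNP0212485.0, 1-[2,4,6-trihydroxy-3,5-bis[(2,4-dihydroxy-3,3-dimethyl-6-oxo-5-propanoylcyclohexa-1,4-dien-1-yl)methyl]phenyl]butan-1-one | CCCC(=O)c1c(O)c(CC2=C(O)C(C)(C)C(O)=C(C(=O)CC)C2=O)c(O)c(CC2=C(O)C(C)(C)C(O)=C(C(=O)CC)C2=O)c1O | target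

**Step count**

Total: 11 steps. Longest linear sequence: 9 steps (steps 1, 2, 3, 6, 7, 8, 9, 10, 11, from phloroglucinol); the cyclobutenone branch (steps 4 and 5) joins at step 6.

**Steps most likely to fail**

Step 8 (bears the label). What may go wrong is a process: the push–pull cyclobutenone may not open below the temperature at which ethoxyacetylene fragments to ketene and ethene. The vinylketene may also be lost by a 1,5-hydrogen shift from a methyl group or by oligomerisation before the alkyne adds, or only one arm may complete the cascade. The fallback uses known chemistry and sets out from 1 and 5. Friedel–Crafts acylation of 1 with propionyl chloride and AlCl3 in PhNO2 gives 1-(2,4,6-trihydroxyphenyl)propan-1-one F1. Geminal C-methylation with MeI and NaOMe in MeOH gives propionylfilicinic acid F2, in which the ring is already dearomatised and acylated. Two-fold reductive alkylation of F2 at its free ring C–H with dialdehyde 5 (Hantzsch ester, L-proline, CH2Cl2) then forms both bridges. The route is rejoined at 20, and steps 4 to 10 are not needed.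

Step 6. What may go wrong: retro-Claisen opening of the strained dione by the amine catalyst or by the water released, slow condensation at the doubly ortho-substituted aldehydes, or addition of a second dione to the alkylidene before hydride transfer. The fallback replaces enol chemistry by cross-coupling and sets out from 5 and 9. Reduction of the two aldehydes of 5 with NaBH4 in THF–MeOH at −20 °C (aldehyde before hindered aryl ketone) gives 1-[2,4,6-tris(benzyloxy)-3,5-bis(hydroxymethyl)phenyl]butan-1-one F3. PBr3 in CH2Cl2 at 0 °C gives 1-[2,4,6-tris(benzyloxy)-3,5-bis(bromomethyl)phenyl]butan-1-one F4. In parallel, 9 is brominated at its ring C–H with N-bromosuccinimide in CH2Cl2 to 2-bromo-3-ethoxy-4,4-dimethylcyclobut-2-en-1-one F5. Zinc insertion into F4 (Zn dust, LiCl, THF) gives the ketone-tolerant bis(benzylzinc bromide) F6. Negishi coupling of F6 with F5 under Pd(PPh3)4 in THF gives 13 directly, so the route is rejoined at 13 and step 7 is not needed either.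

Step 10. What may go wrong: arrest at the enol ester stage, acylation at an enol oxygen of the finished triketone, or base-promoted exchange of the methylene bridges under DMAP. The fallback reverses the order of the last two operations and uses a Lewis-acid C-acylation; it sets out from 18. Hydrogenolysis (H2, Pd/C, EtOAc) gives 1-[2,4,6-trihydroxy-3,5-bis[(2,4-dihydroxy-3,3-dimethyl-6-oxocyclohexa-1,4-dien-1-yl)methyl]phenyl]butan-1-one F7. Friedel–Crafts acylation with propionic anhydride and BF3·OEt2 at 60 °C then acylates the only free ring carbons, those of rings B and C, since ring A is fully substituted. Any O-propanoates are cleaved by K2CO3 in MeOH, and the route is rejoined at 21.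

**Further compounds**

F1 | step 8 | 1-(2,4,6-trihydroxyphenyl)propan-1-one | CCC(=O)c1c(O)cc(O)cc1O
F2 | step 8 | propionylfilicinic acid, 3,5-dihydroxy-4,4-dimethyl-2-propanoylcyclohexa-2,5-dien-1-one | CCC(=O)C1=C(O)C(C)(C)C(O)=CC1=O
F3 | step 6 | 1-[2,4,6-tris(benzyloxy)-3,5-bis(hydroxymethyl)phenyl]butan-1-one | CCCC(=O)c1c(OCc2ccccc2)c(CO)c(OCc2ccccc2)c(CO)c1OCc1ccccc1
F4 | step 6 | 1-[2,4,6-tris(benzyloxy)-3,5-bis(bromomethyl)phenyl]butan-1-one | CCCC(=O)c1c(OCc2ccccc2)c(CBr)c(OCc2ccccc2)c(CBr)c1OCc1ccccc1
F5 | step 6 | 2-bromo-3-ethoxy-4,4-dimethylcyclobut-2-en-1-one | CCOC1=C(Br)C(=O)C1(C)C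
F6 | step 6 | bis(benzylzinc bromide) from F4 | CCCC(=O)c1c(OCc2ccccc2)c(C[Zn]Br)c(OCc2ccccc2)c(C[Zn]Br)c1OCc1ccccc1
F7 | step 10 | 1-[2,4,6-trihydroxy-3,5-bis[(2,4-dihydroxy-3,3-dimethyl-6-oxocyclohexa-1,4-dien-1-yl)methyl]phenyl]butan-1-one | CCCC(=O)c1c(O)c(CC2=C(O)C(C)(C)C(O)=CC2=O)c(O)c(CC2=C(O)C(C)(C)C(O)=CC2=O)c1O
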